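**Plan**
- Retrosynthesis: the four benzyl ethers come off last; the dihydrofuran is cut at O1–C2 (Mitsunobu etherification); ring B is then cut at C3a–C4 and C7–C7a (benzofuran numbering), which separates an oxolane-bearing 3-alkylcyclobutenone (fragment 1) from a chiral triisopropylsilyl ynol ether (fragment 2).
- Enabling feature: ring B is a 5-alkylresorcinol whose carbon between the two oxygens (C3a) carries benzofuran C3, the pattern that a 3-substituted cyclobutenone and an O-silylated ynol deliver in a Danheiser benzannulation.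
- Forward order of rings: γ-lactone → oxolane (cationic 5-exo closure) → cyclobutenone ([2+2] with dichloroketene) → ring B (benzannulation) → dihydrofuran (Mitsunobu) → hydrogenolysis.
- Stereochemistry: oxolane C4 from an Evans alkylation, C3 from a trans-selective lactone aldol, C2 from the trans-selective cationic ring closure; benzofuran C3 and its neighbouring carbinol from an Evans syn aldol, benzofuran C2 by inversion of that carbinol in the Mitsunobu closure.

Key step: step 17

Remark 1: 3-benzyloxy-4-methoxybenzaldehyde and 4-benzyloxy-3-methoxybenzaldehyde are taken as purchased (each is otherwise one benzylation from isovanillin or vanillin).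
Remark 2: enolates, acetylides, alkoxides and phenoxides formed by simple deprotonation are treated as the reacting form of the numbered compound they come from.
Remark 3: the lactone aldol (step 4) is expected to give both carbinol epimers; the anti epimer is drawn for the adduct and the derived triol, and the other is carried along because the later acid ring closure ionises that centre. For the same reason the sp3 ring centre of the transient vinylcyclobutenone in step 17 is left open.
Remark 4: acid is used only before ring B exists (step 6); once the electron-rich ring B is present, an ionised oxolane C2 could alkylate it, so steps 17–21 avoid acid.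

**Fragment 1 (steps 1–9)**

Step 1
Reactants: 1 mono-tert-butyl succinate (4-tert-butoxy-4-oxobutanoic acid); 2 (4S)-4-benzyl-1,3-oxazolidin-2-one
Product: 3 tert-butyl 4-[(4S)-4-benzyl-2-oxo-1,3-oxazolidin-3-yl]-4-oxobutanoate
Conditions: t-BuCOCl, Et3N, THF, −20 °C; then LiCl, 2, −20 °C → rt
Reagents that add atoms: none
Why: N-acylation of the oxazolidinone through the mixed pivalic anhydride (LiCl/Et3N variant) is routine and leaves the tert-butyl ester untouched.

Step 2
Reactants: 3 succinate imide; 4 (3-bromoprop-1-yn-1-yl)trimethylsilane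
Product: 5 tert-butyl (3S)-3-{[(4S)-4-benzyl-2-oxo-1,3-oxazolidin-3-yl]carbonyl}-6-(trimethylsilyl)hex-5-ynoate
Conditions: NaN(SiMe3)2, THF, −78 °C; then 4, −78 → −40 °C
Reagents that add atoms: none
Why: Evans asymmetric alkylation: the imide α-CH2 is deprotonated in preference to the ester α-CH2, and the chelated Z sodium enolate takes the propargylic bromide on the face opposite the auxiliary benzyl group, setting the (S) centre that becomes oxolane C4.

Step 3
Reactants: 5 alkylated imide
Product: 7 (4S)-4-[3-(trimethylsilyl)prop-2-yn-1-yl]oxolan-2-one, via hydroxy ester 6 (not isolated)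
Conditions: LiBH4, MeOH (1 equiv), THF, 0 °C; then CF3CO2H, CH2Cl2, rt
Reagents that add atoms: none
Why: Reductive cleavage of the N-acyloxazolidinone with LiBH4 spares the tert-butyl ester, and acid then lactonises the γ-hydroxy ester with loss of isobutene; the stereocentre is not touched.

Step 4
Reactants: 7 lactone; 8 3-benzyloxy-4-methoxybenzaldehyde
Product: 9 (3R,4S)-3-[(S)-(3-benzyloxy-4-methoxyphenyl)(hydroxy)methyl]-4-[3-(trimethylsilyl)prop-2-yn-1-yl]oxolan-2-one
Conditions: LiN(i-Pr)2, THF, −78 °C; then 8, −78 °C; AcOH quench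
Reagents that add atoms: none
Why: Aldol addition of the lactone lithium enolate: the aldehyde approaches anti to the C4 substituent, so ring centre C3 is set trans by substrate control, while the carbinol centre forms as an epimer mixture that is of no consequence.

Step 5
Reactants: 9 aldol adduct
Product: 10 (1S,2S,3S)-1-(3-benzyloxy-4-methoxyphenyl)-2-(hydroxymethyl)-3-[3-(trimethylsilyl)prop-2-yn-1-yl]butane-1,4-diol
Conditions: LiAlH4, THF, 0 °C; aqueous NaOH work-up
Reagents that add atoms: none
Why: Hydride reduction of the lactone to the diol; the silylated alkyne and the aryl benzyl ether are inert at 0 °C.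

Step 6
Reactants: 10 triol
Product: 12 [(2R,3S,4S)-2-(3-benzyloxy-4-methoxyphenyl)-4-(prop-2-yn-1-yl)oxolan-3-yl]methanol, via silylalkyne oxolane 11 (not isolated)
Conditions: camphor-10-sulfonic acid (cat.), CH2Cl2, 0 °C → rt; then K2CO3, MeOH, rt
Reagents that add atoms: none
Why: Acid-catalysed SN1 cyclodehydration: the p-methoxy-stabilised benzylic cation is captured 5-exo by the hydroxymethyl oxygen on the propargyl-bearing carbon (the other primary alcohol could only form an oxetane), the aryl group settling trans to the C3 substituent so that both carbinol epimers converge on (2R), as in acid closures of lariciresinol-type oxolanes; K2CO3/MeOH then cleaves the C–Si bond.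

Step 7
Reactants: 12 oxolane alcohol
Product: 13 (2R,3S,4S)-2-(3-benzyloxy-4-methoxyphenyl)-3-(benzyloxymethyl)-4-(prop-2-yn-1-yl)oxolane
Conditions: NaH, BnBr, Bu4NI (cat.), THF–DMF, 0 °C → rt
Reagents that add atoms: benzyl bromide, BrCc1ccccc1
Why: Williamson etherification; the primary alkoxide forms and reacts far faster than the alkyne C–H, and a benzyl ether here keeps this alcohol masked through the fluoride and Mitsunobu steps.

Step 8
Reactants: 13 propargyl oxolane; 14 trichloroacetyl chloride
Product: 15 4,4-dichloro-3-{[(3S,4S,5R)-5-(3-benzyloxy-4-methoxyphenyl)-4-(benzyloxymethyl)oxolan-3-yl]methyl}cyclobut-2-en-1-one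
Conditions: Zn–Cu couple, Et2O–MeOCH2CH2OMe, rt, slow addition of 14
Reagents that add atoms: none
Why: [2+2] cycloaddition of dichloroketene (from zinc dechlorination of 14) with a terminal alkyne, the ketene carbonyl carbon bonding to the terminal alkyne carbon to give the 3-substituted dichlorocyclobutenone; dimethoxyethane ties up ZnCl2 and so shields the benzylic oxolane ether.

Step 9
Reactants: 15 dichlorocyclobutenone
Product: 16 3-{[(3S,4S,5R)-5-(3-benzyloxy-4-methoxyphenyl)-4-(benzyloxymethyl)oxolan-3-yl]methyl}cyclobut-2-en-1-one (fragment 1)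
Conditions: Zn, AcOH, Me2NCH2CH2NMe2, EtOH, 0 °C → rt
Reagents that add atoms: none
Why: Reductive dechlorination of the α,α-dichloroketone with zinc in amine-buffered AcOH is the standard completion of the dichloroketene route to 3-alkylcyclobutenones and does not touch benzyl ethers or the oxolane.

**Fragment 2 (steps 10–16)**

Step 10
Reactants: 17 3-(benzyloxy)propanoic acid; 18 (4R)-4-benzyl-1,3-oxazolidin-2-one
Product: 19 (4R)-4-benzyl-3-[3-(benzyloxy)propanoyl]-1,3-oxazolidin-2-one
Conditions: t-BuCOCl, Et3N, THF, −20 °C; then LiCl, 18, −20 °C → rt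
Reagents that add atoms: none
Why: Mixed-anhydride N-acylation of the oxazolidinone, as in step 1.

Step 11
Reactants: 19 imide; 20 4-benzyloxy-3-methoxybenzaldehyde
Product: 21 (4R)-4-benzyl-3-[(2R,3R)-2-(benzyloxymethyl)-3-(4-benzyloxy-3-methoxyphenyl)-3-hydroxypropanoyl]-1,3-oxazolidin-2-one
Conditions: n-Bu2BOTf, i-Pr2NEt, CH2Cl2, −78 → 0 °C; 20, −78 → 0 °C; pH 7 buffer, MeOH, H2O2
Reagents that add atoms: none
Why: Evans syn aldol: the Z dibutylboron enolate reacts through a Zimmerman–Traxler chair on the face opposite the auxiliary benzyl group, setting both (R) centres (the future benzofuran C3 and the syn carbinol); the covalent boron enolate of the β-benzyloxy imide should not β-eliminate at these temperatures.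

Step 12
Reactants: 21 syn aldol
Product: 22 (4R)-4-benzyl-3-[(2R,3R)-2-(benzyloxymethyl)-3-(4-benzyloxy-3-methoxyphenyl)-3-(tert-butyldimethylsilyloxy)propanoyl]-1,3-oxazolidin-2-one
Conditions: t-BuMe2SiOTf, 2,6-lutidine, CH2Cl2, 0 °C
Reagents that add atoms: tert-butyldimethylsilyl trifluoromethanesulfonate, CC(C)(C)[Si](C)(C)OS(=O)(=O)C(F)(F)F
Why: Silylation of a hindered secondary alcohol with the silyl triflate and a hindered pyridine base is standard and blocks retro-aldol cleavage in the following steps.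

Step 13
Reactants: 22 silylated imide
Product: 23 (2R,3R)-2-(benzyloxymethyl)-3-(4-benzyloxy-3-methoxyphenyl)-3-(tert-butyldimethylsilyloxy)propan-1-ol
Conditions: LiBH4, MeOH (1 equiv), THF, 0 °C
Reagents that add atoms: none
Why: Reductive removal of the oxazolidinone auxiliary with LiBH4 gives the primary alcohol without touching the α-centre and returns the auxiliary.

Step 14
Reactants: 23 alcohol
Product: 24 (2R,3R)-2-(benzyloxymethyl)-3-(4-benzyloxy-3-methoxyphenyl)-3-(tert-butyldimethylsilyloxy)propanal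
Conditions: Dess–Martin periodinane, NaHCO3, CH2Cl2, rt
Reagents that add atoms: none
Why: Buffered Dess–Martin oxidation is neutral enough to deliver the α-branched, doubly β-oxygenated aldehyde without epimerisation or elimination; it is used crude.

Step 15
Reactants: 24 aldehyde
Product: 25 {[(1R,2R)-2-(benzyloxymethyl)-1-(4-benzyloxy-3-methoxyphenyl)but-3-yn-1-yl]oxy}(tert-butyl)dimethylsilane
Conditions: dimethyl (1-diazo-2-oxopropyl)phosphonate, K2CO3, MeOH, 0 °C → rt
Reagents that add atoms: dimethyl (1-diazo-2-oxopropyl)phosphonate, COP(=O)(OC)C(=[N+]=[N-])C(C)=O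
Why: Seyferth–Gilbert homologation in its Ohira–Bestmann form turns the aldehyde into the terminal alkyne under carbonate/methanol conditions mild enough for α-branched aldehydes, so the propargylic centre should be kept.

Step 16
Reactants: 25 terminal alkyne
Product: 27 {[(3R,4R)-3-(benzyloxymethyl)-4-(4-benzyloxy-3-methoxyphenyl)-4-(tert-butyldimethylsilyloxy)but-1-yn-1-yl]oxy}tri(propan-2-yl)silane (fragment 2), via lithium ynolate 26 (not isolated)
Conditions: n-BuLi, THF, −78 °C; t-BuOOLi (from t-BuOOH and LiN(SiMe3)2), −78 → 0 °C; i-Pr3SiOTf, −78 → 0 °C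
Reagents that add atoms: tert-butyl hydroperoxide, CC(C)(C)OO; triisopropylsilyl trifluoromethanesulfonate, CC(C)[Si](OS(=O)(=O)C(F)(F)F)(C(C)C)C(C)C
Why: Oxidation of a lithium acetylide by lithium tert-butyl peroxide transfers oxygen to the terminal carbon to give the ynolate, which the bulky silyl triflate traps on oxygen to give the siloxyalkyne; the propargylic C–H is not acidic enough to be affected.

**Union and endgame (steps 17–21)**

Step 17
Reactants: 16 cyclobutenone (fragment 1); 27 siloxyalkyne (fragment 2)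
Product: 32 ring B phenol (free OH at C5; triisopropylsilyloxy at C3; chiral side chain at C4; oxolanylmethyl at C1), via vinylketene 28 (not isolated), via vinylcyclobutenone 29 (not isolated), via dienylketene 30 (not isolated), via cyclohexadienone 31 (not isolated)
Conditions: 27 (1.2 equiv), toluene, 80 °C then 110 °C, sealed tube, Ar
Reagents that add atoms: none
Why: Danheiser benzannulation: thermal four-electron electrocyclic opening of 16 gives vinylketene 28, whose ketene C=C bond adds to the ynol ether in a [2+2] step with the alkyne carbon remote from oxygen bonding to the ketene carbonyl carbon; the resulting 4-vinylcyclobutenone 29 reopens to dienylketene 30, which closes to dienone 31 and tautomerises to phenol 32. The closest known reaction is the union of 3-alkylcyclobutenones with triisopropylsilyl ynol ethers to give resorcinol monosilyl ethers; the partners here are only larger and α-branched. Ring B closes in the six-electron electrocyclic mode between the ketene carbon and the terminal methylene of 30, and the one stereocentre formed on the way (the sp3 ring carbon of 29) is erased again, so no new stereocentre needs control. The selectivity required is regiochemical, and the oxygen-induced polarisation of the alkyne places the side chain between the two ring B oxygens while the ketene oxygen emerges as the only free phenol. No acid, base or metal is present, so the five existing stereocentres, the silyl ethers and the benzylic ethers are not at risk, and the slight excess of 27 keeps the product phenol from being acylated by unreacted ketene.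

Step 18
Reactants: 32 ring B phenol
Product: 33 methyl ether of 32 (OMe at ring B C5; both silyl ethers retained)
Conditions: MeI, K2CO3, DMF, rt
Reagents that add atoms: iodomethane, CI
Why: Williamson methylation of the only free phenol; the hindered aryl triisopropylsilyl ether and the alkyl silyl ether survive carbonate in an aprotic solvent, so the two ring B oxygens stay differentiated.

Step 19
Reactants: 33 methyl ether
Product: 34 2-[(1R,2R)-3-benzyloxy-1-(4-benzyloxy-3-methoxyphenyl)-1-hydroxypropan-2-yl]-5-{[(3S,4S,5R)-5-(3-benzyloxy-4-methoxyphenyl)-4-(benzyloxymethyl)oxolan-3-yl]methyl}-3-methoxyphenol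
Conditions: Bu4NF, THF, 0 °C → rt
Reagents that add atoms: none
Why: Fluoride cleaves both silyl ethers in one operation, releasing exactly the phenol and the benzylic alcohol needed for ring closure while the four benzyl ethers keep every other hydroxyl masked.

Step 20
Reactants: 34 phenol–alcohol
Product: 35 (2S,3R)-2-(4-benzyloxy-3-methoxyphenyl)-3-(benzyloxymethyl)-6-{[(3S,4S,5R)-5-(3-benzyloxy-4-methoxyphenyl)-4-(benzyloxymethyl)oxolan-3-yl]methyl}-4-methoxy-2,3-dihydro-1-benzofuran
Conditions: PPh3, i-PrO2CN=NCO2i-Pr, THF, 0 °C → rt, high dilution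
Reagents that add atoms: none
Why: Intramolecular Mitsunobu etherification (5-exo-tet): the phenol displaces the activated syn carbinol with inversion, which gives the 2,3-trans ring and the (2S) centre; should the electron-rich benzylic centre react through an ion pair instead, collapse trans to the C3 substituent leads to the same isomer, and the neutral medium spares the oxolane.

Step 21
Reactants: 35 tetra-O-benzyl ether
Product: 36 [(2S,3R)-2-(4-hydroxy-3-methoxyphenyl)-6-{[(3S,4S,5R)-5-(3-hydroxy-4-methoxyphenyl)-4-(hydroxymethyl)oxolan-3-yl]methyl}-4-methoxy-2,3-dihydro-1-benzofuran-3-yl]methanol (CNP0242386.1)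
Conditions: H2 (1 atm), Pd/C, EtOAc–MeOH, rt, stopped after four equivalents of H2
Reagents that add atoms: none
Why: Catalytic hydrogenolysis removes the two aryl and two primary alkyl benzyl ethers; under neutral conditions the two hindered, ring-bound benzylic C–O bonds should react much more slowly, so stopping at the calculated uptake should leave both heterocycles intact.

**Compound list**

1 | 4-tert-butoxy-4-oxobutanoic acid | CC(C)(C)OC(=O)CCC(=O)O | starting material
2 | (4S)-4-benzyl-1,3-oxazolidin-2-one | O=C1N[C@@H](Cc2ccccc2)CO1 | starting material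
3 | tert-butyl 4-[(4S)-4-benzyl-2-oxo-1,3-oxazolidin-3-yl]-4-oxobutanoate | CC(C)(C)OC(=O)CCC(=O)N1C(=O)OC[C@@H]1Cc1ccccc1 | intermediate
4 | (3-bromoprop-1-yn-1-yl)trimethylsilane | C[Si](C)(C)C#CCBr | starting material
5 | tert-butyl (3S)-3-{[(4S)-4-benzyl-2-oxo-1,3-oxazolidin-3-yl]carbonyl}-6-(trimethylsilyl)hex-5-ynoate | CC(C)(C)OC(=O)C[C@H](CC#C[Si](C)(C)C)C(=O)N1C(=O)OC[C@@H]1Cc1ccccc1 | intermediate
6 | tert-butyl (3S)-3-(hydroxymethyl)-6-(trimethylsilyl)hex-5-ynoate | CC(C)(C)OC(=O)C[C@H](CC#C[Si](C)(C)C)CO | intermediate (not isolated)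
7 | (4S)-4-[3-(trimethylsilyl)prop-2-yn-1-yl]oxolan-2-one | O=C1C[C@H](CC#C[Si](C)(C)C)CO1 | intermediate
8 | 3-benzyloxy-4-methoxybenzaldehyde | COc1ccc(C=O)cc1OCc1ccccc1 | starting material
9 | (3R,4S)-3-[(S)-(3-benzyloxy-4-methoxyphenyl)(hydroxy)methyl]-4-[3-(trimethylsilyl)prop-2-yn-1-yl]oxolan-2-one (anti epimer drawn; carbinol epimer carried along) | O=C1OC[C@@H](CC#C[Si](C)(C)C)[C@@H]1[C@H](O)c1ccc(OC)c(OCc2ccccc2)c1 | intermediate
10 | (1S,2S,3S)-1-(3-benzyloxy-4-methoxyphenyl)-2-(hydroxymethyl)-3-[3-(trimethylsilyl)prop-2-yn-1-yl]butane-1,4-diol (C1 epimer carried along) | COc1ccc([C@@H](O)[C@H](CO)[C@H](CC#C[Si](C)(C)C)CO)cc1OCc1ccccc1 | intermediate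
11 | {(2R,3S,4S)-2-(3-benzyloxy-4-methoxyphenyl)-4-[3-(trimethylsilyl)prop-2-yn-1-yl]oxolan-3-yl}methanol | COc1ccc([C@@H]2OC[C@@H](CC#C[Si](C)(C)C)[C@H]2CO)cc1OCc1ccccc1 | intermediate (not isolated)
12 | [(2R,3S,4S)-2-(3-benzyloxy-4-methoxyphenyl)-4-(prop-2-yn-1-yl)oxolan-3-yl]methanol | COc1ccc([C@@H]2OC[C@@H](CC#C)[C@H]2CO)cc1OCc1ccccc1 | intermediate
13 | (2R,3S,4S)-2-(3-benzyloxy-4-methoxyphenyl)-3-(benzyloxymethyl)-4-(prop-2-yn-1-yl)oxolane | COc1ccc([C@@H]2OC[C@@H](CC#C)[C@H]2COCc2ccccc2)cc1OCc1ccccc1 | intermediate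
14 | trichloroacetyl chloride | ClC(Cl)(Cl)C(Cl)=O | starting material
15 | 4,4-dichloro-3-{[(3S,4S,5R)-5-(3-benzyloxy-4-methoxyphenyl)-4-(benzyloxymethyl)oxolan-3-yl]methyl}cyclobut-2-en-1-one | COc1ccc([C@@H]2OC[C@@H](CC3=CC(=O)C3(Cl)Cl)[C@H]2COCc2ccccc2)cc1OCc1ccccc1 | intermediate
16 | 3-{[(3S,4S,5R)-5-(3-benzyloxy-4-methoxyphenyl)-4-(benzyloxymethyl)oxolan-3-yl]methyl}cyclobut-2-en-1-one (fragment 1) | COc1ccc([C@@H]2OC[C@@H](CC3=CC(=O)C3)[C@H]2COCc2ccccc2)cc1OCc1ccccc1 | intermediate
17 | 3-(benzyloxy)propanoic acid | OC(=O)CCOCc1ccccc1 | starting material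
18 | (4R)-4-benzyl-1,3-oxazolidin-2-one | O=C1N[C@H](Cc2ccccc2)CO1 | starting material
19 | (4R)-4-benzyl-3-[3-(benzyloxy)propanoyl]-1,3-oxazolidin-2-one | O=C(CCOCc1ccccc1)N1C(=O)OC[C@H]1Cc1ccccc1 | intermediate
20 | 4-benzyloxy-3-methoxybenzaldehyde | COc1cc(C=O)ccc1OCc1ccccc1 | starting material
21 | (4R)-4-benzyl-3-[(2R,3R)-2-(benzyloxymethyl)-3-(4-benzyloxy-3-methoxyphenyl)-3-hydroxypropanoyl]-1,3-oxazolidin-2-one | O=C([C@H](COCc1ccccc1)[C@@H](O)c1ccc(OCc2ccccc2)c(OC)c1)N1C(=O)OC[C@H]1Cc1ccccc1 | intermediate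
22 | (4R)-4-benzyl-3-[(2R,3R)-2-(benzyloxymethyl)-3-(4-benzyloxy-3-methoxyphenyl)-3-(tert-butyldimethylsilyloxy)propanoyl]-1,3-oxazolidin-2-one | O=C([C@H](COCc1ccccc1)[C@@H](O[Si](C)(C)C(C)(C)C)c1ccc(OCc2ccccc2)c(OC)c1)N1C(=O)OC[C@H]1Cc1ccccc1 | intermediate
23 | (2R,3R)-2-(benzyloxymethyl)-3-(4-benzyloxy-3-methoxyphenyl)-3-(tert-butyldimethylsilyloxy)propan-1-ol | OC[C@H](COCc1ccccc1)[C@@H](O[Si](C)(C)C(C)(C)C)c1ccc(OCc2ccccc2)c(OC)c1 | intermediate
24 | (2R,3R)-2-(benzyloxymethyl)-3-(4-benzyloxy-3-methoxyphenyl)-3-(tert-butyldimethylsilyloxy)propanal | O=C[C@H](COCc1ccccc1)[C@@H](O[Si](C)(C)C(C)(C)C)c1ccc(OCc2ccccc2)c(OC)c1 | intermediate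
25 | {[(1R,2R)-2-(benzyloxymethyl)-1-(4-benzyloxy-3-methoxyphenyl)but-3-yn-1-yl]oxy}(tert-butyl)dimethylsilane | C#C[C@H](COCc1ccccc1)[C@@H](O[Si](C)(C)C(C)(C)C)c1ccc(OCc2ccccc2)c(OC)c1 | intermediate
26 | lithium (3R,4R)-3-(benzyloxymethyl)-4-(4-benzyloxy-3-methoxyphenyl)-4-(tert-butyldimethylsilyloxy)but-1-yn-1-olate | [Li+].[O-]C#C[C@H](COCc1ccccc1)[C@@H](O[Si](C)(C)C(C)(C)C)c1ccc(OCc2ccccc2)c(OC)c1 | intermediate (not isolated)
27 | {[(3R,4R)-3-(benzyloxymethyl)-4-(4-benzyloxy-3-methoxyphenyl)-4-(tert-butyldimethylsilyloxy)but-1-yn-1-yl]oxy}tri(propan-2-yl)silane (fragment 2) | CC(C)[Si](OC#C[C@H](COCc1ccccc1)[C@@H](O[Si](C)(C)C(C)(C)C)c1ccc(OCc2ccccc2)c(OC)c1)(C(C)C)C(C)C | intermediate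
28 | 3-{[(3S,4S,5R)-5-(3-benzyloxy-4-methoxyphenyl)-4-(benzyloxymethyl)oxolan-3-yl]methyl}buta-1,3-dien-1-one (vinylketene) | COc1ccc([C@@H]2OC[C@@H](CC(=C)C=C=O)[C@H]2COCc2ccccc2)cc1OCc1ccccc1 | intermediate (not isolated)
29 | 2-[(1R,2R)-side chain]-3-(triisopropylsilyloxy)-4-{3-[(3S,4S,5R)-oxolan-3-yl]prop-1-en-2-yl}cyclobut-2-en-1-one (both epimers at ring C4; side chain and oxolane substituted as in 27 and 16) | COc1ccc([C@@H]2OC[C@@H](CC(=C)C3C(=O)C([C@H](COCc4ccccc4)[C@@H](O[Si](C)(C)C(C)(C)C)c4ccc(OCc5ccccc5)c(OC)c4)=C3O[Si](C(C)C)(C(C)C)C(C)C)[C@H]2COCc2ccccc2)cc1OCc1ccccc1 | intermediate (not isolated)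
30 | dienylketene from ring opening of 29 (ketene carbon and isopropenyl-type unit cis on the central C=C) | COc1ccc([C@@H]2OC[C@@H](CC(=C)/C=C(O[Si](C(C)C)(C(C)C)C(C)C)\C(=C=O)[C@H](COCc3ccccc3)[C@@H](O[Si](C)(C)C(C)(C)C)c3ccc(OCc4ccccc4)c(OC)c3)[C@H]2COCc2ccccc2)cc1OCc1ccccc1 | intermediate (not isolated)
31 | cyclohexa-2,4-dien-1-one tautomer of 32 | COc1ccc([C@@H]2OC[C@@H](CC3=CC(O[Si](C(C)C)(C(C)C)C(C)C)=C([C@H](COCc4ccccc4)[C@@H](O[Si](C)(C)C(C)(C)C)c4ccc(OCc5ccccc5)c(OC)c4)C(=O)C3)[C@H]2COCc2ccccc2)cc1OCc1ccccc1 | intermediate (not isolated)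
32 | 2-[(1R,2R)-3-benzyloxy-1-(4-benzyloxy-3-methoxyphenyl)-1-(tert-butyldimethylsilyloxy)propan-2-yl]-5-{[(3S,4S,5R)-5-(3-benzyloxy-4-methoxyphenyl)-4-(benzyloxymethyl)oxolan-3-yl]methyl}-3-(triisopropylsilyloxy)phenol | COc1ccc([C@@H]2OC[C@@H](Cc3cc(O[Si](C(C)C)(C(C)C)C(C)C)c([C@H](COCc4ccccc4)[C@@H](O[Si](C)(C)C(C)(C)C)c4ccc(OCc5ccccc5)c(OC)c4)c(O)c3)[C@H]2COCc2ccccc2)cc1OCc1ccccc1 | intermediate
33 | methyl ether of 32: {2-[(1R,2R)-3-benzyloxy-1-(4-benzyloxy-3-methoxyphenyl)-1-(tert-butyldimethylsilyloxy)propan-2-yl]-5-{[(3S,4S,5R)-5-(3-benzyloxy-4-methoxyphenyl)-4-(benzyloxymethyl)oxolan-3-yl]methyl}-3-methoxyphenoxy}tri(propan-2-yl)silane | COc1ccc([C@@H]2OC[C@@H](Cc3cc(O[Si](C(C)C)(C(C)C)C(C)C)c([C@H](COCc4ccccc4)[C@@H](O[Si](C)(C)C(C)(C)C)c4ccc(OCc5ccccc5)c(OC)c4)c(OC)c3)[C@H]2COCc2ccccc2)cc1OCc1ccccc1 | intermediate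
34 | 2-[(1R,2R)-3-benzyloxy-1-(4-benzyloxy-3-methoxyphenyl)-1-hydroxypropan-2-yl]-5-{[(3S,4S,5R)-5-(3-benzyloxy-4-methoxyphenyl)-4-(benzyloxymethyl)oxolan-3-yl]methyl}-3-methoxyphenol | COc1ccc([C@@H]2OC[C@@H](Cc3cc(O)c([C@H](COCc4ccccc4)[C@@H](O)c4ccc(OCc5ccccc5)c(OC)c4)c(OC)c3)[C@H]2COCc2ccccc2)cc1OCc1ccccc1 | intermediate
35 | (2S,3R)-2-(4-benzyloxy-3-methoxyphenyl)-3-(benzyloxymethyl)-6-{[(3S,4S,5R)-5-(3-benzyloxy-4-methoxyphenyl)-4-(benzyloxymethyl)oxolan-3-yl]methyl}-4-methoxy-2,3-dihydro-1-benzofuran | COc1ccc([C@@H]2OC[C@@H](Cc3cc(OC)c4c(c3)O[C@H](c3ccc(OCc5ccccc5)c(OC)c3)[C@H]4COCc3ccccc3)[C@H]2COCc2ccccc2)cc1OCc1ccccc1 | intermediate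
36 | [(2S,3R)-2-(4-hydroxy-3-methoxyphenyl)-6-{[(3S,4S,5R)-5-(3-hydroxy-4-methoxyphenyl)-4-(hydroxymethyl)oxolan-3-yl]methyl}-4-methoxy-2,3-dihydro-1-benzofuran-3-yl]methanol (CNP0242386.1) | COc1ccc([C@@H]2OC[C@@H](Cc3cc(OC)c4c(c3)O[C@H](c3ccc(O)c(OC)c3)[C@H]4CO)[C@H]2CO)cc1O | target

**Step count**

Total: 21 steps. Longest linear sequence: 14 steps (steps 1–9, then 17–21); fragment 2 takes 7 steps (10–16).

**Steps most likely to fail, with fallbacks**

Step 17 (benzannulation). The [2+2] step between ketene 28 and the bulky, α-branched ynol ether 27 may be too slow at the temperature at which 16 opens, so that the ketene recloses or oligomerises, and 27 may undergo a thermal 1,3-silyl shift to a silylketene before it is consumed. The fallback generates the same ketene irreversibly at room temperature. Setting out from 16, brief heating in wet THF opens the ring and hydrates the ketene to 3-{[(3S,4S,5R)-5-(3-benzyloxy-4-methoxyphenyl)-4-(benzyloxymethyl)oxolan-3-yl]methyl}but-3-enoic acid F1. 1-Chloro-N,N,2-trimethylprop-1-en-1-amine in CH2Cl2 at 0 °C converts this under neutral conditions into the corresponding but-3-enoyl chloride F2. Et3N then dehydrochlorinates F2 at 0–25 °C in the presence of 27, so that 28 is formed and taken up by ketene–siloxyalkyne [2+2] cycloaddition at a temperature where neither partner decomposes. The cycloadduct 29 is isolated and only then warmed in toluene for its electrocyclic opening and closure, which returns to the route at 32.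

Step 8 (dichloroketene cycloaddition). ZnCl2 together with the acid chloride may ionise or cleave the electron-rich benzylic ether of the oxolane (epimerisation at C2 or ring opening), and the alkyne may be consumed only sluggishly while the ketene polymerises. The fallback is a keteniminium [2+2] cycloaddition without zinc or chlorine. Setting out from 13, N,N-dimethylacetamide, (CF3SO2)2O and 2,4,6-collidine in 1,2-dichloroethane should give N,N-dimethyl-3-{[(3S,4S,5R)-5-(3-benzyloxy-4-methoxyphenyl)-4-(benzyloxymethyl)oxolan-3-yl]methyl}cyclobut-2-en-1-iminium trifluoromethanesulfonate F3. Aqueous NaHCO3 hydrolyses F3 directly to 16, so that 15 and step 9 are bypassed.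

Step 20 (Mitsunobu ring closure). The activated p-alkoxybenzylic alcohol may ionise and lose the neighbouring proton to give a stilbene-type alkene, or be captured by the hydrazide, instead of being displaced by the phenol. The fallback is a dehydrative SN1 ring closure. Setting out from 34, catalytic pyridinium p-toluenesulfonate in (CF3)2CHOH–CH2Cl2 at 0 °C ionises the benzylic alcohol, and the neighbouring phenol captures the cation trans to the C3 substituent, which returns to the route at 35. Short contact time is needed so that the oxolane benzylic ether is not ionised as well. This fallback makes no new compound (F0).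

**Further compounds**

F1 | step 17 | 3-{[(3S,4S,5R)-5-(3-benzyloxy-4-methoxyphenyl)-4-(benzyloxymethyl)oxolan-3-yl]methyl}but-3-enoic acid | COc1ccc([C@@H]2OC[C@@H](CC(=C)CC(=O)O)[C@H]2COCc2ccccc2)cc1OCc1ccccc1
F2 | step 17 | 3-{[(3S,4S,5R)-5-(3-benzyloxy-4-methoxyphenyl)-4-(benzyloxymethyl)oxolan-3-yl]methyl}but-3-enoyl chloride | COc1ccc([C@@H]2OC[C@@H](CC(=C)CC(=O)Cl)[C@H]2COCc2ccccc2)cc1OCc1ccccc1
F3 | step 8 | N,N-dimethyl-3-{[(3S,4S,5R)-5-(3-benzyloxy-4-methoxyphenyl)-4-(benzyloxymethyl)oxolan-3-yl]methyl}cyclobut-2-en-1-iminium trifluoromethanesulfonate | COc1ccc([C@@H]2OC[C@@H](CC3=CC(=[N+](C)C)C3)[C@H]2COCc2ccccc2)cc1OCc1ccccc1.[O-]S(=O)(=O)C(F)(F)F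
F0 | step 20 | none | none
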